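**Plan**

- Retrosynthesis: the 4'-O–sulfonyl bond of a masked phenol is cut first, then the O1–C8a bond of the pyranone (ring C), then the C2–C3 bond of the resulting 1,3-diketone. This leaves a ring-A methyl ketone and a ring-B benzoate.
- Enabling feature: C8a of ring A is the only unsubstituted carbon ortho to C4a and lies para to the C6 methoxy group. A 2,3,4-trimethoxybenzoyl unit can therefore accept the enol oxygen at that C–H under oxidation, without a pre-installed oxygen or halogen.
- Forward: the ring-B phenol is tosylated, a crossed Claisen condensation makes C2–C3 and joins rings A and B through the three-carbon chain, ring C (the only ring formed) closes by anodic C–H/O–H coupling, and the sulfonate is hydrolysed.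
- Stereochemistry: the target is a planar flavone without any stereocentre, so no configuration has to be set.

Key step: step 3

Remark: the molecule has no stereogenic element, so the achiral compound itself is the single species asked for; diketone 6 is drawn as the diketo tautomer although it should exist mainly as the chelated enol.

**Route**

Step 1
Reactants: 1 methyl syringate; 2 p-toluenesulfonyl chloride
Product: 3 methyl 3,5-dimethoxy-4-(tosyloxy)benzoate
Conditions: K2CO3, acetone, reflux
Reagents that add atoms: none
Why: Phenol O-sulfonylation (tosylation) of the carbonate-generated phenoxide should be clean because the phenol is the only acidic nucleophile and the methyl ester is inert to carbonate in acetone.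

Step 2
Reactants: 4 2,3,4-trimethoxyacetophenone; 3 methyl 3,5-dimethoxy-4-(tosyloxy)benzoate
Product: 6 1-(2,3,4-trimethoxyphenyl)-3-[3,5-dimethoxy-4-(tosyloxy)phenyl]propane-1,3-dione, via lithium 1-(2,3,4-trimethoxyphenyl)ethenolate 5 (not isolated)
Conditions: LiHMDS (3 equiv), THF, −78 °C; then 3, −78 °C to rt; 1 M HCl work-up
Reagents that add atoms: none
Why: In this crossed Claisen condensation the preformed lithium enolate is acylated at carbon by the non-enolisable benzoate and excess amide base traps the product as its diketonate, which drives the equilibrium, while the aryl tosylate, screened by two ortho methoxy groups, should resist attack at sulfur at low temperature.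

Step 3
Reactants: 6 1-(2,3,4-trimethoxyphenyl)-3-[3,5-dimethoxy-4-(tosyloxy)phenyl]propane-1,3-dione
Product: 7 2-[3,5-dimethoxy-4-(tosyloxy)phenyl]-5,6,7-trimethoxy-4H-chromen-4-one (4'-O-tosyl ageconyflavone C)
Conditions: constant-current electrolysis, undivided cell, graphite anode, Pt cathode, nBu4NBF4 (0.1 M), HFIP/CH2Cl2 4:1, rt, ca. 2.2 F/mol
Reagents that add atoms: none
Why: Proposed new method: one-electron oxidation at the anode should place the hole on the 2,3,4-trimethoxybenzoyl ring, the most electron-rich π-system of 6, giving a radical cation that hexafluoroisopropanol stabilises and that carries positive charge at the free carbon para to the central methoxy group; the oxygen of the enolised ring-B carbonyl adds to that carbon, and proton loss, a second electron transfer and loss of the ring proton restore aromaticity while protons are reduced to hydrogen at the cathode. The closest known reaction types are anodic intramolecular dehydrogenative C–O couplings of electron-rich arenes (benzocoumarins from biaryl-2-carboxylic acids, benzoxazoles from anilides) and the iron(III)-mediated oxidative closure of α-aryl ketone enols to benzofurans; new here are a 1,3-diketone enol as the oxygen nucleophile and a pyranone as the ring formed. Ring C closes by six-membered attack of oxygen on an sp2 ring carbon (formally 6-endo-trig with respect to the C4a–C8a bond), and no stereocentre is created. The step needs ring A to react in preference to ring B, and C–H substitution in preference to ipso attack at the methoxy-bearing ortho carbon. The sulfonyloxy and acyl groups raise the oxidation potential of ring B, whose two methoxy groups are only meta to each other, so the hole should stay on ring A, and the unhindered site para to a methoxy group is the position of highest positive charge. Ring A has only one ortho C–H, so the 5,6,7-trimethoxy pattern follows unambiguously.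

Step 4
Reactants: 7 2-[3,5-dimethoxy-4-(tosyloxy)phenyl]-5,6,7-trimethoxy-4H-chromen-4-one
Product: 8 2-(4-hydroxy-3,5-dimethoxyphenyl)-5,6,7-trimethoxy-4H-chromen-4-one (ageconyflavone C)
Conditions: KOH (aq., 4 equiv), 1,4-dioxane, 60 °C; then 1 M HCl
Reagents that add atoms: none
Why: Sulfonate ester hydrolysis by hydroxide attack at sulfur (S–O cleavage) should expel the 4'-phenoxide, a good leaving group because it is conjugated through ring B to the pyranone carbonyl, while the methyl ethers are untouched, no methylating by-product can form in the absence of methanol, and acidification returns the free phenol.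

**Compound list**

1 | methyl syringate (methyl 4-hydroxy-3,5-dimethoxybenzoate) | COC(=O)c1cc(OC)c(O)c(OC)c1 | starting material
2 | p-toluenesulfonyl chloride | Cc1ccc(S(=O)(=O)Cl)cc1 | starting material
3 | methyl 3,5-dimethoxy-4-(tosyloxy)benzoate | COC(=O)c1cc(OC)c(OS(=O)(=O)c2ccc(C)cc2)c(OC)c1 | intermediate
4 | 2,3,4-trimethoxyacetophenone | CC(=O)c1ccc(OC)c(OC)c1OC | starting material
5 | lithium 1-(2,3,4-trimethoxyphenyl)ethenolate | [Li+].[O-]C(=C)c1ccc(OC)c(OC)c1OC | intermediate (not isolated)
6 | 1-(2,3,4-trimethoxyphenyl)-3-[3,5-dimethoxy-4-(tosyloxy)phenyl]propane-1,3-dione | COc1ccc(C(=O)CC(=O)c2cc(OC)c(OS(=O)(=O)c3ccc(C)cc3)c(OC)c2)c(OC)c1OC | intermediate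
7 | 2-[3,5-dimethoxy-4-(tosyloxy)phenyl]-5,6,7-trimethoxy-4H-chromen-4-one (4'-O-tosyl ageconyflavone C) | COc1cc(-c2cc(=O)c3c(OC)c(OC)c(OC)cc3o2)cc(OC)c1OS(=O)(=O)c1ccc(C)cc1 | intermediate
8 | ageconyflavone C, 2-(4-hydroxy-3,5-dimethoxyphenyl)-5,6,7-trimethoxy-4H-chromen-4-one | COc1cc(-c2cc(=O)c3c(OC)c(OC)c(OC)cc3o2)cc(OC)c1O | target

**Count**

Total steps: 4. Longest linear sequence: 4 steps (1 → 3 → 6 → 7 → 8).

**Steps most likely to fail**

1. Step 3 (proposed new method). The closure may not compete with over-oxidation of the electron-rich product, with anodic dimerisation of the diketone at its central carbon, with non-oxidative ipso displacement of the ortho methoxy group, or with attack on ring B. The fallback uses known chemistry and sets out from 3. Commercial 6-hydroxy-2,3,4-trimethoxyacetophenone (CC(=O)c1c(O)cc(OC)c(OC)c1OC) is converted into its dianion with LiHMDS (3.5 equiv, THF, −78 °C) and acylated with 3 to give 1-(6-hydroxy-2,3,4-trimethoxyphenyl)-3-[3,5-dimethoxy-4-(tosyloxy)phenyl]propane-1,3-dione F1. Acid-catalysed cyclodehydration (cat. H2SO4, AcOH, 90 °C) should then close the pyranone through the phenol oxygen and return to the route at 7.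

2. Step 2. Sulfonyl transfer from the aryl tosylate to the enolate or the amide base, or stalling of the acylation once the product diketonate has consumed base, may lower the conversion. The fallback sets out from 4 and replaces the ester electrophile by an aldehyde, so that one equivalent of enolate at −78 °C suffices. Commercial syringaldehyde (COc1cc(C=O)cc(OC)c1O) is tosylated with 2 (K2CO3, acetone, reflux) to 4-formyl-2,6-dimethoxyphenyl 4-methylbenzenesulfonate F2. Aldol addition of enolate 5 (from 4, LiHMDS 1.05 equiv, THF, −78 °C, cold quench) should give racemic 3-hydroxy-1-(2,3,4-trimethoxyphenyl)-3-[3,5-dimethoxy-4-(tosyloxy)phenyl]propan-1-one F3. Oxidation of the β-hydroxy ketone with Dess–Martin periodinane (CH2Cl2, rt) removes the transient stereocentre and returns to the route at 6.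

3. Step 4. Hydroxide may add to C2 of the pyranone and the opened diketone may fragment by retro-Claisen cleavage faster than the sulfonate is hydrolysed. The fallback changes the masking group to one that is lost at room temperature; it sets out from 1 and repeats the closure of step 3 on the triflate. Triflation of 1 (Tf2O, pyridine, CH2Cl2, 0 °C) gives methyl 3,5-dimethoxy-4-(trifluoromethylsulfonyloxy)benzoate F4. Claisen condensation with enolate 5 as in step 2 gives 1-(2,3,4-trimethoxyphenyl)-3-[3,5-dimethoxy-4-(trifluoromethylsulfonyloxy)phenyl]propane-1,3-dione F5. Anodic closure as in step 3, with ring B deactivated still more strongly, gives 2-[3,5-dimethoxy-4-(trifluoromethylsulfonyloxy)phenyl]-5,6,7-trimethoxy-4H-chromen-4-one F6. Brief treatment with Et4NOH in aqueous dioxane at rt should cleave the aryl triflate and arrive at 8.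

**Further compounds**

F1 | step 3 | 1-(6-hydroxy-2,3,4-trimethoxyphenyl)-3-[3,5-dimethoxy-4-(tosyloxy)phenyl]propane-1,3-dione | COc1cc(O)c(C(=O)CC(=O)c2cc(OC)c(OS(=O)(=O)c3ccc(C)cc3)c(OC)c2)c(OC)c1OC
F2 | step 2 | 4-formyl-2,6-dimethoxyphenyl 4-methylbenzenesulfonate | Cc1ccc(S(=O)(=O)Oc2c(OC)cc(C=O)cc2OC)cc1
F3 | step 2 | racemic 3-hydroxy-1-(2,3,4-trimethoxyphenyl)-3-[3,5-dimethoxy-4-(tosyloxy)phenyl]propan-1-one | COc1ccc(C(=O)CC(O)c2cc(OC)c(OS(=O)(=O)c3ccc(C)cc3)c(OC)c2)c(OC)c1OC
F4 | step 4 | methyl 3,5-dimethoxy-4-(trifluoromethylsulfonyloxy)benzoate | COC(=O)c1cc(OC)c(OS(=O)(=O)C(F)(F)F)c(OC)c1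
F5 | step 4 | 1-(2,3,4-trimethoxyphenyl)-3-[3,5-dimethoxy-4-(trifluoromethylsulfonyloxy)phenyl]propane-1,3-dione | COc1ccc(C(=O)CC(=O)c2cc(OC)c(OS(=O)(=O)C(F)(F)F)c(OC)c2)c(OC)c1OC
F6 | step 4 | 2-[3,5-dimethoxy-4-(trifluoromethylsulfonyloxy)phenyl]-5,6,7-trimethoxy-4H-chromen-4-one | COc1cc(-c2cc(=O)c3c(OC)c(OC)c(OC)cc3o2)cc(OC)c1OS(=O)(=O)C(F)(F)F
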